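**Synthesis plan**

1. Numbering and cuts: the seven-membered ring is C1 (carbinol carrying the crotonoyl chain C2–C4, C15), C5 (O-angelate), C6 (lactone O), C7 (bears C11–C13), C8, C9 (CHOH), C10 (CH–CH3). The retrosynthesis cuts, in order, C9–H (back to the ketone), the angelate ester bond, the C5–O and C6–O(lactone) bonds (back to a C5=C6 alkene through a C1–C5 epoxide and an iodolactonisation), then C10–C1 by a retro-Claisen that contracts the cyclohept-4-enone to a 2-ethylidene-5-alkenyl oxolane, and last C5=C1 (olefination) and C7–C11 (conjugate addition).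
2. Enabling feature: the C9 oxygen is flanked by the vicinal C10/C1 pair and lies 1,5 to the oxygenated C5–C6 edge, which is a masked cyclohept-4-enone (C9=O, C5=C6, bond C10–C1); C6–C7–C8–C9 with the C6 oxygen is the skeleton of a γ-butenolide.
3. Forward order: the five-membered ring is bought as a butenolide and carried as lactone, then as oxolane. The C5=C1 enol silyl ether is attached by olefination, and the [3,3] shift turns the oxolane into the seven-membered carbocycle. The cis-fused α-methylene γ-lactone and a transient C1–C5 epoxide then close in one pot, the epoxide is hydrolysed, C5 is angeloylated and C9 is reduced last.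
4. Stereochemistry: C7 comes from the butenolide centre (anti cuprate addition). C10 and C1 come from C6 and the two alkene geometries through the chair-like Claisen. C6 and C5 come from anti iodolactonisation, epoxide closure and inverting hydrolysis. C9 comes from hydride delivery directed by the C1 hydroxyl.

Key step: step 10

Assumption: the (R)-enantiomer of butenolide 1 is taken as a catalogue chemical, and paraformaldehyde serves as the source of formaldehyde 12.

**Route**

Step 1
Reactants: 1 (R)-5-(hydroxymethyl)furan-2(5H)-one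
Product: 2 (R)-5-[(tert-butyldimethylsilyloxy)methyl]furan-2(5H)-one
Conditions: TBSCl, imidazole, CH2Cl2, 0 °C to rt
Reagents that add atoms: tert-butyldimethylsilyl chloride (TBSCl), CC(C)(C)[Si](C)(C)Cl
Why: Imidazole-mediated silylation of the primary alcohol is routine for this butenolide and leaves the stereocentre untouched.

Step 2
Reactants: 2 (R)-5-[(tert-butyldimethylsilyloxy)methyl]furan-2(5H)-one; 3 2-bromo-3,3-diethoxyprop-1-ene
Product: 6 (4S,5R)-5-[(tert-butyldimethylsilyloxy)methyl]-4-(3,3-diethoxyprop-1-en-2-yl)oxolan-2-one, via vinyllithium 4 (not isolated), via divinylcuprate 5 (not isolated)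
Conditions: 3, t-BuLi (2 equiv per bromide), Et2O, −78 °C; CuBr·SMe2 (0.5 equiv per vinyllithium), −78 to −40 °C; then 2, −78 °C; aq. NH4Cl/NH3
Reagents that add atoms: none
Why: Bromine–lithium exchange gives the acrolein-acetal vinyllithium, whose Gilman cuprate should undergo conjugate addition to the butenolide on the face anti to the C6 siloxymethyl group, so that C7 is set trans to C6.

Step 3
Reactants: 6 (4S,5R)-5-[(tert-butyldimethylsilyloxy)methyl]-4-(3,3-diethoxyprop-1-en-2-yl)oxolan-2-one; 7 1,1-dibromoethane
Product: 9 tert-butyl{[(2R,3S,5Z)-3-(3,3-diethoxyprop-1-en-2-yl)-5-ethylideneoxolan-2-yl]methoxy}dimethylsilane, via geminal dizinc reagent 8 (not isolated)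
Conditions: Zn, PbCl2 (cat.), TiCl4, TMEDA, THF, 0 to 25 °C; then 6 and 7, 25 °C; aq. K2CO3; Et3N-deactivated silica
Reagents that add atoms: none
Why: Takai–Utimoto alkylidenation with the low-valent titanium ethylidene should convert the lactone carbonyl into the exocyclic enol ether with the methyl group cis to the ring oxygen (Z, away from the ring methylene), and the amine-buffered, non-basic reagent should spare the acetal and C7.

Step 4
Reactants: 9 tert-butyl{[(2R,3S,5Z)-3-(3,3-diethoxyprop-1-en-2-yl)-5-ethylideneoxolan-2-yl]methoxy}dimethylsilane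
Product: 10 [(2R,3S,5Z)-3-(3,3-diethoxyprop-1-en-2-yl)-5-ethylideneoxolan-2-yl]methanol
Conditions: Bu4NF, THF, 0 °C
Reagents that add atoms: none
Why: Fluoride cleavage of the primary silyl ether runs under basic conditions that the acid-labile enol ether and acetal tolerate.

Step 5
Reactants: 10 [(2R,3S,5Z)-3-(3,3-diethoxyprop-1-en-2-yl)-5-ethylideneoxolan-2-yl]methanol
Product: 11 (2R,3S,5Z)-3-(3,3-diethoxyprop-1-en-2-yl)-5-ethylideneoxolane-2-carbaldehyde
Conditions: SO3·pyridine, DMSO, i-Pr2NEt, CH2Cl2, 0 °C
Reagents that add atoms: none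
Why: Parikh–Doering oxidation is acid-free and should give the α-alkoxy aldehyde (C5) without touching the enol ether, the trans C6/C7 arrangement being the stable one should C6 enolise.

Step 6
Reactants: 12 formaldehyde (as paraformaldehyde); 13 bis(2,2,2-trifluoroethyl) phosphite
Product: 14 bis(2,2,2-trifluoroethyl) (hydroxymethyl)phosphonate
Conditions: Et3N (cat.), THF, 60 °C
Reagents that add atoms: none
Why: Pudovik addition of the P–H bond to formaldehyde gives the hydroxymethylphosphonate whose carbon becomes C1.

Step 7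
Reactants: 14 bis(2,2,2-trifluoroethyl) (hydroxymethyl)phosphonate
Product: 15 bis(2,2,2-trifluoroethyl) [(tert-butyldimethylsilyloxy)methyl]phosphonate
Conditions: TBSCl, imidazole, DMF, rt
Reagents that add atoms: tert-butyldimethylsilyl chloride (TBSCl), CC(C)(C)[Si](C)(C)Cl
Why: Silylation of the primary alcohol installs the silyl group that later becomes the enol silyl ether and then the protected C1 carbinol.

Step 8
Reactants: 15 bis(2,2,2-trifluoroethyl) [(tert-butyldimethylsilyloxy)methyl]phosphonate; 16 (E)-but-2-enoyl chloride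
Product: 18 bis(2,2,2-trifluoroethyl) [(E)-1-(tert-butyldimethylsilyloxy)-2-oxopent-3-en-1-yl]phosphonate (racemic), via lithiated phosphonate 17 (not isolated)
Conditions: LiN(SiMe3)2 (2 equiv), THF, −98 °C, short metalation; then 16, −98 to −78 °C; AcOH quench
Reagents that add atoms: none
Why: C-acylation of the phosphonate carbanion by the acid chloride at very low temperature, with a second equivalent of base to take up the more acidic product proton, is the usual route to bis(trifluoroethyl) β-keto phosphonates and should outrun silyl migration or loss of trifluoroethoxide.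

Step 9
Reactants: 11 (2R,3S,5Z)-3-(3,3-diethoxyprop-1-en-2-yl)-5-ethylideneoxolane-2-carbaldehyde; 18 bis(2,2,2-trifluoroethyl) [(E)-1-(tert-butyldimethylsilyloxy)-2-oxopent-3-en-1-yl]phosphonate
Product: 20 (1E,4E)-2-(tert-butyldimethylsilyloxy)-1-[(2R,3S,5Z)-3-(3,3-diethoxyprop-1-en-2-yl)-5-ethylideneoxolan-2-yl]hexa-1,4-dien-3-one, via potassium phosphonate enolate 19 (not isolated)
Conditions: KN(SiMe3)2, 18-crown-6, THF, −78 °C; then 11, −78 to −40 °C; Et3N-deactivated silica
Reagents that add atoms: none
Why: In this Still–Gennari-type Horner–Wadsworth–Emmons olefination the electron-poor bis(trifluoroethyl) phosphonate under dissociating conditions should eliminate from the kinetic adduct, placing the acyl group cis and the siloxy group trans to C6, and the geometric isomer is removed by chromatography.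

Step 10
Reactants: 20 (1E,4E)-2-(tert-butyldimethylsilyloxy)-1-[(2R,3S,5Z)-3-(3,3-diethoxyprop-1-en-2-yl)-5-ethylideneoxolan-2-yl]hexa-1,4-dien-3-one
Product: 21 (2R,3R,6R)-3-[(E)-but-2-enoyl]-3-(tert-butyldimethylsilyloxy)-6-(3,3-diethoxyprop-1-en-2-yl)-2-methylcyclohept-4-en-1-one
Conditions: degassed o-xylene, 130–140 °C, base-washed silanised sealed glass, argon
Reagents that add atoms: none
Why: A concerted suprafacial [3,3]-sigmatropic (Claisen) shift exchanges the C6–O bond for a C10–C1 bond between the exocyclic enol ether C10=C9–O and the allyl unit C6–C5=C1, and formation of the C9 carbonyl makes it irreversible. The closest known reaction type is the thermal Claisen ring expansion of 2-alkylidene-5-alkenyl tetrahydrofurans to cyclohept-4-enones. The carbocycle closes by two-carbon ring expansion of the oxolane through a six-centre array bridged by C7–C8, an 8-oxabicyclo[3.2.1]octene-like chair that is the only geometry able to give the cis C5=C6 ring alkene. C10 is set by the Z enol ether (methyl cis to oxygen goes axial) and C1 by the enol silyl ether geometry (siloxy trans to C6 goes equatorial), both relayed from the C6 centre that is consumed, so that methyl, siloxy group and the exo C7 side chain end on one face. The step needs complete chair-type transfer without enol ether migration or C10 epimerisation; the ring constraint excludes the boat, the siloxy donor on the allyl terminus should lower the barrier, and neutral base-washed glassware with no acid or base present protects the enol ethers and C10.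

Step 11
Reactants: 21 (2R,3R,6R)-3-[(E)-but-2-enoyl]-3-(tert-butyldimethylsilyloxy)-6-(3,3-diethoxyprop-1-en-2-yl)-2-methylcyclohept-4-en-1-one
Product: 22 2-[(1R,4R,5R)-4-[(E)-but-2-enoyl]-4-hydroxy-5-methyl-6-oxocyclohept-2-en-1-yl]prop-2-enal
Conditions: 48% aq. HF, MeCN, 0 °C to rt
Reagents that add atoms: water, O
Why: Aqueous HF should hydrolyse the diethyl acetal to the 2-substituted propenal and cleave the tertiary silyl ether in one operation, with no stereocentre involved and the C1 carbinol shielded from ionisation by its α-carbonyl.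

Step 12
Reactants: 22 2-[(1R,4R,5R)-4-[(E)-but-2-enoyl]-4-hydroxy-5-methyl-6-oxocyclohept-2-en-1-yl]prop-2-enal
Product: 23 2-[(1R,4R,5R)-4-[(E)-but-2-enoyl]-4-hydroxy-5-methyl-6-oxocyclohept-2-en-1-yl]prop-2-enoic acid
Conditions: NaClO2, NaH2PO4, 2-methylbut-2-ene, t-BuOH/H2O, 0 °C to rt
Reagents that add atoms: sodium chlorite, [Na+].[O-]Cl=O
Why: Pinnick oxidation with a hypochlorite scavenger converts the enal into the acrylic acid under buffered conditions that leave ketones, alkenes and the tertiary alcohol alone.

Step 13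
Reactants: 23 2-[(1R,4R,5R)-4-[(E)-but-2-enoyl]-4-hydroxy-5-methyl-6-oxocyclohept-2-en-1-yl]prop-2-enoic acid
Product: 25 epoxy lactone (cis-fused α-methylene γ-lactone at C6/C7; C1–C5 epoxide on the face of the lactone oxygen; C9 ketone; 1-crotonoyl; 10-methyl), via iodolactone 24 (not isolated)
Conditions: I2, NaHCO3, MeCN, 0 °C, dark; then K2CO3, rt; Na2S2O3 work-up
Reagents that add atoms: none
Why: In the iodolactonisation the C7-tethered carboxylate opens the iodonium ion of the C5=C6 alkene at C6 from its own face (cis-fused five-membered lactone, iodide at C5 on the opposite face), and the C1 alkoxide, anti to that iodide, then displaces it with inversion in a Williamson-type epoxide closure, so C6 and C5 are fixed by anti addition and backside attack.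

Step 14
Reactants: 25 epoxy lactone
Product: 26 C1,C5-diol (5-hydroxyl trans to the lactone oxygen and trans to the 1-hydroxyl; C9 ketone)
Conditions: HClO4 (cat.), THF/H2O, rt
Reagents that add atoms: water, O
Why: Acid-catalysed hydrolysis of the epoxy ketone should take place by attack of water at the secondary C5 with inversion, because the tertiary C1 is deactivated by its α-carbonyl, and C1 keeps its configuration since its C–O bond is not broken.

Step 15
Reactants: 26 C1,C5-diol; 27 angelic acid [(Z)-2-methylbut-2-enoic acid]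
Product: 29 C9-keto angelate (5-O-angeloyl, free 1-hydroxyl), via mixed anhydride 28 (not isolated)
Conditions: 27, 2,4,6-trichlorobenzoyl chloride, Et3N, toluene, rt; then 26, 70 °C, no DMAP
Reagents that add atoms: none
Why: Yamaguchi-type esterification through the angelic 2,4,6-trichlorobenzoic mixed anhydride should acylate only the secondary C5 hydroxyl (the tertiary C1 hydroxyl is inert) and, without a nucleophilic catalyst, should avoid angelate-to-tiglate isomerisation.

Step 16
Reactants: 29 C9-keto angelate
Product: 30 target CNP0149130.1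
Conditions: Me4NBH(OAc)3, MeCN/AcOH, −30 °C
Reagents that add atoms: none
Why: In this Evans–Saksena hydroxyl-directed reduction the boron-bound C1 oxygen should deliver hydride through a six-membered transition state to the C9 ketone from the face of the C1 hydroxyl, giving the 1,3-anti diol, while the conjugated and more hindered C2 ketone (five-membered delivery) should react more slowly and esters, lactone and alkenes are not touched.

**Compound list**

1 | (R)-5-(hydroxymethyl)furan-2(5H)-one | O=C1O[C@@H](CO)C=C1 | starting material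
2 | (R)-5-[(tert-butyldimethylsilyloxy)methyl]furan-2(5H)-one | O=C1O[C@@H](CO[Si](C)(C)C(C)(C)C)C=C1 | intermediate
3 | 2-bromo-3,3-diethoxyprop-1-ene | C=C(Br)C(OCC)OCC | starting material
4 | (3,3-diethoxyprop-1-en-2-yl)lithium | [Li]C(=C)C(OCC)OCC | intermediate (not isolated)
5 | lithium bis(3,3-diethoxyprop-1-en-2-yl)cuprate | [Li+].C=C([Cu-]C(=C)C(OCC)OCC)C(OCC)OCC | intermediate (not isolated)
6 | (4S,5R)-5-[(tert-butyldimethylsilyloxy)methyl]-4-(3,3-diethoxyprop-1-en-2-yl)oxolan-2-one (4,5-trans) | O=C1O[C@@H](CO[Si](C)(C)C(C)(C)C)[C@H](C(=C)C(OCC)OCC)C1 | intermediate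
7 | 1,1-dibromoethane | CC(Br)Br | starting material
8 | 1,1-bis(bromozincio)ethane (geminal dizinc reagent, passed on to titanium) | CC([Zn]Br)[Zn]Br | intermediate (not isolated)
9 | tert-butyl{[(2R,3S,5Z)-3-(3,3-diethoxyprop-1-en-2-yl)-5-ethylideneoxolan-2-yl]methoxy}dimethylsilane | C/C=C1\O[C@@H](CO[Si](C)(C)C(C)(C)C)[C@H](C(=C)C(OCC)OCC)C1 | intermediate
10 | [(2R,3S,5Z)-3-(3,3-diethoxyprop-1-en-2-yl)-5-ethylideneoxolan-2-yl]methanol | C/C=C1\O[C@@H](CO)[C@H](C(=C)C(OCC)OCC)C1 | intermediate
11 | (2R,3S,5Z)-3-(3,3-diethoxyprop-1-en-2-yl)-5-ethylideneoxolane-2-carbaldehyde | C/C=C1\O[C@@H](C=O)[C@H](C(=C)C(OCC)OCC)C1 | intermediate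
12 | formaldehyde (used as paraformaldehyde) | C=O | starting material
13 | bis(2,2,2-trifluoroethyl) phosphite | O=[PH](OCC(F)(F)F)OCC(F)(F)F | starting material
14 | bis(2,2,2-trifluoroethyl) (hydroxymethyl)phosphonate | OCP(=O)(OCC(F)(F)F)OCC(F)(F)F | intermediate
15 | bis(2,2,2-trifluoroethyl) [(tert-butyldimethylsilyloxy)methyl]phosphonate | CC(C)(C)[Si](C)(C)OCP(=O)(OCC(F)(F)F)OCC(F)(F)F | intermediate
16 | (E)-but-2-enoyl chloride (crotonoyl chloride) | C/C=C/C(=O)Cl | starting material
17 | α-lithio derivative of phosphonate 15 | [Li]C(O[Si](C)(C)C(C)(C)C)P(=O)(OCC(F)(F)F)OCC(F)(F)F | intermediate (not isolated)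
18 | bis(2,2,2-trifluoroethyl) [(E)-1-(tert-butyldimethylsilyloxy)-2-oxopent-3-en-1-yl]phosphonate (racemic) | C/C=C/C(=O)C(O[Si](C)(C)C(C)(C)C)P(=O)(OCC(F)(F)F)OCC(F)(F)F | intermediate
19 | potassium salt of phosphonate 18 | [K+].C/C=C/C(=O)[C-](O[Si](C)(C)C(C)(C)C)P(=O)(OCC(F)(F)F)OCC(F)(F)F | intermediate (not isolated)
20 | (1E,4E)-2-(tert-butyldimethylsilyloxy)-1-[(2R,3S,5Z)-3-(3,3-diethoxyprop-1-en-2-yl)-5-ethylideneoxolan-2-yl]hexa-1,4-dien-3-one (acyl cis, siloxy trans to the oxolane carbon) | C/C=C1\O[C@@H](/C=C(/O[Si](C)(C)C(C)(C)C)C(=O)/C=C/C)[C@H](C(=C)C(OCC)OCC)C1 | intermediate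
21 | (2R,3R,6R)-3-[(E)-but-2-enoyl]-3-(tert-butyldimethylsilyloxy)-6-(3,3-diethoxyprop-1-en-2-yl)-2-methylcyclohept-4-en-1-one (methyl, siloxy and side chain on one face) | C=C(C(OCC)OCC)[C@@H]1CC(=O)[C@H](C)[C@@](O[Si](C)(C)C(C)(C)C)(C(=O)/C=C/C)C=C1 | intermediate
22 | 2-[(1R,4R,5R)-4-[(E)-but-2-enoyl]-4-hydroxy-5-methyl-6-oxocyclohept-2-en-1-yl]prop-2-enal | C=C(C=O)[C@@H]1CC(=O)[C@H](C)[C@@](O)(C(=O)/C=C/C)C=C1 | intermediate
23 | 2-[(1R,4R,5R)-4-[(E)-but-2-enoyl]-4-hydroxy-5-methyl-6-oxocyclohept-2-en-1-yl]prop-2-enoic acid | C=C(C(=O)O)[C@@H]1CC(=O)[C@H](C)[C@@](O)(C(=O)/C=C/C)C=C1 | intermediate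
24 | iodolactone: cis-fused α-methylene γ-lactone (C6–O, C7), 5-iodide trans to the lactone oxygen and to the free 1-hydroxyl, C9 ketone | C=C1C(=O)O[C@@H]2[C@H]1CC(=O)[C@H](C)[C@@](O)(C(=O)/C=C/C)[C@H]2I | intermediate (not isolated)
25 | epoxy lactone: cis-fused α-methylene γ-lactone, C1–C5 epoxide cis to the lactone oxygen, 1-[(E)-crotonoyl], 10-methyl, C9 ketone | C=C1C(=O)O[C@@H]2[C@H]1CC(=O)[C@H](C)[C@]3(C(=O)/C=C/C)O[C@H]23 | intermediate
26 | C1,C5-diol: cis-fused α-methylene γ-lactone, 5-hydroxyl trans to the lactone oxygen and to the 1-hydroxyl, C9 ketone | C=C1C(=O)O[C@@H]2[C@H]1CC(=O)[C@H](C)[C@@](O)(C(=O)/C=C/C)[C@H]2O | intermediate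
27 | angelic acid, (Z)-2-methylbut-2-enoic acid | O=C(O)/C(C)=C\C | starting material
28 | angelic 2,4,6-trichlorobenzoic anhydride | C/C=C(/C)C(=O)OC(=O)c1c(Cl)cc(Cl)cc1Cl | intermediate (not isolated)
29 | C9-keto angelate: as 26 with the 5-hydroxyl esterified by angelic acid, free 1-hydroxyl | C=C1C(=O)O[C@@H]2[C@H]1CC(=O)[C@H](C)[C@@](O)(C(=O)/C=C/C)[C@H]2OC(=O)/C(C)=C\C | intermediate
30 | CNP0149130.1: cis-fused α-methylene γ-lactone, 5-O-angelate trans to the lactone oxygen, 1-hydroxy-1-[(E)-crotonoyl] with hydroxyl trans to the angelate, 10-methyl cis to the 1-hydroxyl, 9-hydroxyl trans to the 10-methyl | C=C1C(=O)O[C@@H]2[C@H]1C[C@@H](O)[C@H](C)[C@@](O)(C(=O)/C=C/C)[C@H]2OC(=O)/C(C)=C\C | target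

**Step count and risks**

Total step count: 16. Longest linear sequence: 13 steps (steps 1–5 and 9–16 from butenolide 1); the phosphonate arm (steps 6–8) joins at step 9.

The three steps most likely to fail:

Step 9. The fully substituted, doubly stabilised phosphonate anion may add slowly to the α-branched aldehyde and eliminate without kinetic control, so that the enol silyl ether geometry needed for C1 is not obtained cleanly, and C6 may epimerise during a long reaction. The fallback builds the acyl group after the olefination and sets out from aldehyde 11 and phosphonate 15. Phosphonate 15 is carboxylated with methyl chloroformate under the conditions of step 8 to methyl 2-[bis(2,2,2-trifluoroethoxy)phosphoryl]-2-(tert-butyldimethylsilyloxy)acetate F1, the better precedented ester-type Still–Gennari reagent. Its potassium salt (KN(SiMe3)2, 18-crown-6, −78 °C) with 11 should give the 2-siloxy acrylate with the ester cis to the oxolane carbon, methyl (E)-2-(tert-butyldimethylsilyloxy)-3-[(2R,3S,5Z)-3-(3,3-diethoxyprop-1-en-2-yl)-5-ethylideneoxolan-2-yl]prop-2-enoate F2. MeNH(OMe)·HCl with i-PrMgCl at −20 °C turns it into the N-methoxy-N-methyl amide F3, and (E)-prop-1-enyllithium (from (E)-1-bromoprop-1-ene and t-BuLi, −78 °C) converts this amide into dienone 20, where the route is rejoined.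

Step 10. At the temperature the shift needs, the cross-conjugated siloxy dienone may be lost to competing processes (proton-catalysed migration of the exocyclic enol ether into the ring, Nazarov-type closure or oligomerisation of the enone), and the acyl acceptor on the allyl terminus may slow the formation of the congested C10–C1 bond. The fallback removes the acceptor before the rearrangement and sets out from 20. Luche reduction (NaBH4, CeCl3·7H2O, MeOH, −78 °C) gives the dienol (1E,4E)-2-(tert-butyldimethylsilyloxy)-1-[(2R,3S,5Z)-3-(3,3-diethoxyprop-1-en-2-yl)-5-ethylideneoxolan-2-yl]hexa-1,4-dien-3-ol F4 as a mixture at the new carbinol, which is silylated (Et3SiCl, imidazole) to the triethylsilyl ether F5. F5 carries only donor groups on the allyl terminus and is rearranged thermally as in step 10 to the cycloheptenone bis-silyl ether F6, with the same transfer of configuration to C10 and C1. Aqueous HF in MeCN then frees both hydroxyls and the enal to give the dihydroxy enal F7, and MnO2 in CH2Cl2 oxidises only the allylic C2 carbinol back to the enone, returning to the route at hydroxy enal 22.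

Step 16. Chemoselectivity may be lost because the C1 hydroxyl can also direct hydride to the neighbouring C2 carbonyl, giving over-reduction or mixtures. The fallback sets out from 29, accepts reduction of both ketones and corrects the oxidation level afterwards. An excess of Me4NBH(OAc)3 at higher temperature gives the C2,C9-diol F8, the C9 configuration still being set by delivery from the C1 hydroxyl. MnO2 in CH2Cl2 then re-oxidises only the allylic C2 carbinol to the crotonoyl ketone and gives target 30.

Further compounds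
F1 | step 9 | methyl 2-[bis(2,2,2-trifluoroethoxy)phosphoryl]-2-(tert-butyldimethylsilyloxy)acetate | COC(=O)C(O[Si](C)(C)C(C)(C)C)P(=O)(OCC(F)(F)F)OCC(F)(F)F
F2 | step 9 | methyl (E)-2-(tert-butyldimethylsilyloxy)-3-[(2R,3S,5Z)-3-(3,3-diethoxyprop-1-en-2-yl)-5-ethylideneoxolan-2-yl]prop-2-enoate | C/C=C1\O[C@@H](/C=C(/O[Si](C)(C)C(C)(C)C)C(=O)OC)[C@H](C(=C)C(OCC)OCC)C1
F3 | step 9 | (E)-2-(tert-butyldimethylsilyloxy)-3-[(2R,3S,5Z)-3-(3,3-diethoxyprop-1-en-2-yl)-5-ethylideneoxolan-2-yl]-N-methoxy-N-methylprop-2-enamide | C/C=C1\O[C@@H](/C=C(/O[Si](C)(C)C(C)(C)C)C(=O)N(C)OC)[C@H](C(=C)C(OCC)OCC)C1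
F4 | step 10 | (1E,4E)-2-(tert-butyldimethylsilyloxy)-1-[(2R,3S,5Z)-3-(3,3-diethoxyprop-1-en-2-yl)-5-ethylideneoxolan-2-yl]hexa-1,4-dien-3-ol (carbinol epimers) | C/C=C1\O[C@@H](/C=C(/O[Si](C)(C)C(C)(C)C)C(O)/C=C/C)[C@H](C(=C)C(OCC)OCC)C1
F5 | step 10 | triethylsilyl ether of F4 | C/C=C1\O[C@@H](/C=C(/O[Si](C)(C)C(C)(C)C)C(O[Si](CC)(CC)CC)/C=C/C)[C@H](C(=C)C(OCC)OCC)C1
F6 | step 10 | (2R,3R,6R)-3-(tert-butyldimethylsilyloxy)-6-(3,3-diethoxyprop-1-en-2-yl)-2-methyl-3-[(E)-1-(triethylsilyloxy)but-2-en-1-yl]cyclohept-4-en-1-one | C=C(C(OCC)OCC)[C@@H]1CC(=O)[C@H](C)[C@@](O[Si](C)(C)C(C)(C)C)(C(O[Si](CC)(CC)CC)/C=C/C)C=C1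
F7 | step 10 | 2-[(1R,4R,5R)-4-hydroxy-4-[(E)-1-hydroxybut-2-en-1-yl]-5-methyl-6-oxocyclohept-2-en-1-yl]prop-2-enal | C=C(C=O)[C@@H]1CC(=O)[C@H](C)[C@@](O)(C(O)/C=C/C)C=C1
F8 | step 16 | 2,9-diol: target 30 with the C2 ketone reduced to the allylic carbinol (C2 epimers) | C=C1C(=O)O[C@@H]2[C@H]1C[C@@H](O)[C@H](C)[C@@](O)(C(O)/C=C/C)[C@H]2OC(=O)/C(C)=C\C
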